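**Retrosynthetic overview**
1. Target 15 ⇐ bicyclic acylphloroglucinol 13 (C7 prenyl endo) by one aerobic radical cascade: C3–C2′ bond (homoadamantane), O2 capture, 7-exo peroxyl closure (1,2-dioxepane), second O2 capture, then OOH → OH.
2. 13 ⇐ monocyclic acylphloroglucinol 10 (used as enol pivalate 11) by Markovnikov, cation-type closure of the lavandulyl carbon C8 onto the benzoyl-bearing C1 (bicyclo[3.3.1] ring).
3. 10 ⇐ quaternary malonate 6 + prenylated benzoylacetone 9 by a polyketide-style double Claisen closure of the trione ring; this fixes which ring carbon carries benzoyl, prenyl and the geranyl/lavandulyl pair.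
4. All absolute configuration comes from (R)-lavandulol 1 (C7). Ring order: trione ring → bicyclo[3.3.1] ring → homoadamantane → dioxepane.

**Assumptions and labels**
- (R)-(–)-Lavandulol 1 is bought as the single enantiomer (it is the natural form; otherwise it comes from lipase resolution of the cheap racemate).
- Labels: C1 (benzoyl-bearing), C2, C3 (prenyl-bearing), C4, C5 (geranyl-bearing) and C9 form the trione ring; C6, C7, C8 come from lavandulyl; C1′–C3′ is the prenyl on C7; C1″–C3″ is the prenyl on C3.
- Geranyl = (2E)-3,7-dimethylocta-2,6-dien-1-yl; prenyl = 3-methylbut-2-en-1-yl; lavandulyl = 5-methyl-2-(prop-1-en-2-yl)hex-4-en-1-yl.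
- Step 5 sets C5 without control, so 10 is formed as a 1:1 pair with its C5 epimer (same constitution, lavandulyl centre unchanged). The pair is not separated at that stage; the epimer is acylated and cyclised alongside in steps 6 and 7 and is removed by chromatography at the end of step 7, where it has become the C7-exo diastereomer of 13. Numbers, names and SMILES for 10 to 13 refer to the series with the C5 configuration of the target.

**Route**

Step 1
Reactants: 1 (R)-lavandulol
Product: 2 (R)-lavandulyl iodide
Conditions: PPh3, I2, imidazole, CH2Cl2, 0 → 23 °C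
Reagents that add atoms: iodine, I-I
Why: Appel-type iodination replaces the primary OH by SN2 attack of iodide on the alkoxyphosphonium ion; the neighbouring stereocentre is not touched and stays R.

Step 2
Reactants: 2 (R)-lavandulyl iodide; 3 dimethyl malonate
Product: 4 dimethyl 2-[(2S)-lavandulyl]propanedioate
Conditions: NaH (1.1 equiv), 3 (3 equiv), THF–DMF, 0 → 60 °C
Reagents that add atoms: none
Why: Malonic ester alkylation (SN2) of a primary iodide, with excess malonate to suppress dialkylation; the stereocentre is untouched (the descriptor becomes S only through the priority change).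

Step 3
Reactants: 4 dimethyl 2-[(2S)-lavandulyl]propanedioate; 5 geranyl bromide
Product: 6 dimethyl 2-geranyl-2-[(2S)-lavandulyl]propanedioate
Conditions: NaH (1.2 equiv), THF–DMF, 0 → 23 °C
Reagents that add atoms: none
Why: Second malonic ester alkylation, SN2 at the unhindered allylic CH2 with retention of the E alkene; the new quaternary carbon carries two identical esters and is not yet stereogenic.

Step 4
Reactants: 7 1-phenylbutane-1,3-dione; 8 prenyl bromide
Product: 9 7-methyl-1-phenyloct-6-ene-1,3-dione
Conditions: LiN(iPr)2 (2.1 equiv), THF, –78 → 0 °C; then 8, –78 → 0 °C; cold dilute aq. HCl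
Reagents that add atoms: none
Why: γ-Alkylation of a β-diketone dianion; the more basic terminal carbanion reacts, so the prenyl group ends up on the carbon that becomes C3.

Step 5
Reactants: 6 dimethyl 2-geranyl-2-[(2S)-lavandulyl]propanedioate; 9 7-methyl-1-phenyloct-6-ene-1,3-dione
Product: 10 (6S)-2-benzoyl-6-geranyl-3,5-dihydroxy-6-[(2S)-lavandulyl]-4-prenylcyclohexa-2,4-dien-1-one
Conditions: 9 (2.5 equiv), LiN(iPr)2 (5.2 equiv), THF, –78 → 0 °C; then 6, 0 → 50 °C; aq. HCl to pH 3
Reagents that add atoms: none
Why: Polyketide-style double Claisen condensation (dianion acylation followed by Dieckmann-type closure, the ring closure a benzophenone synthase performs): the terminal carbanion of 9 acylates one ester of the non-enolisable diester 6 and the β-diketonate carbon then closes the only possible (six-membered) ring on the second ester; the two esters of 6 are diastereotopic but not differentiated, so C5 is set without control and 10 is obtained as a 1:1 pair with its C5 epimer, which is not separated here.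

Step 6
Reactants: 10 (6S)-2-benzoyl-6-geranyl-3,5-dihydroxy-6-[(2S)-lavandulyl]-4-prenylcyclohexa-2,4-dien-1-one (together with its unseparated C5 epimer)
Product: 11 (6S)-4-benzoyl-6-geranyl-3-hydroxy-6-[(2S)-lavandulyl]-5-oxo-2-prenylcyclohexa-1,3-dien-1-yl 2,2-dimethylpropanoate
Conditions: t-BuCOCl (1.1 equiv), Et3N (1.2 equiv), DMAP (5 mol %), CH2Cl2, –20 → 0 °C
Reagents that add atoms: pivaloyl chloride, CC(C)(C)C(=O)Cl
Why: O-Acylation of the non-chelated vinylogous-acid OH at C4 (DMAP lets the acyl group settle where the hydrogen bond of the benzoyl enol is kept), which turns the otherwise more nucleophilic prenyl-bearing C3 into an inert enol-ester carbon so that only C1 can act as the carbon nucleophile in step 7; no stereocentre is touched and the accompanying C5 epimer is acylated in the same way.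

Step 7
Reactants: 11 (6S)-4-benzoyl-6-geranyl-3-hydroxy-6-[(2S)-lavandulyl]-5-oxo-2-prenylcyclohexa-1,3-dien-1-yl 2,2-dimethylpropanoate (together with its unseparated C5 epimer)
Product: 13 (1S,5S,7S)-1-benzoyl-5-geranyl-4-hydroxy-8,8-dimethyl-3,7-diprenylbicyclo[3.3.1]non-3-ene-2,9-dione (C7 prenyl endo), via bicyclic enol pivalate 12 (not isolated)
Conditions: C36H52CoN2O2 (divalent cobalt complex of N,N′-bis(3,5-di-tert-butylsalicylidene)-1,2-cyclohexanediamine, 5 mol %), N-fluoro-2,4,6-trimethylpyridinium tetrafluoroborate (1.5 equiv), PhSiH3 (1.2 equiv), PhCF3, 0 °C; aq. Na2S2O3 wash; then MeOH, K2CO3 (10 mol %), 0 °C; chromatography under argon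
Reagents that add atoms: none
Why: Proposed new method: hydrogen-atom transfer from a cobalt hydride to the only 1,1-disubstituted alkene (the isopropenyl group; the four trisubstituted alkenes react far more slowly) gives the tertiary C8 radical, which is oxidised through the alkylcobalt to a cation-like tetravalent-cobalt species and captured at C1 by the benzoyl triketonate (ionised by the 2,4,6-trimethylpyridine that is released), closing the bicyclo[3.3.1] ring as in the cation-triggered cyclisation of type A biosynthesis; the tether can reach C1 only on the face that carries C6, so C1 is fixed by the bridge and the (6S)/(2S) pairing of 11 places the C7 prenyl group endo, whereas the accompanying C5 epimer can only close to the C7-exo diastereomer, which is removed by the chromatography that follows the methanolysis freeing the C2–C4 enol; the closest known reaction types are cobalt-salen hydrogen-atom-transfer/radical–polar crossover cycloisomerisations of alkenes with O- and C-nucleophiles and base-buffered tertiary-cation closures of dearomatised acylphloroglucinols to type A cores.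

Step 8
Reactants: 13 (1S,5S,7S)-1-benzoyl-5-geranyl-4-hydroxy-8,8-dimethyl-3,7-diprenylbicyclo[3.3.1]non-3-ene-2,9-dione
Product: 15 CNP0148771.1 (target), via tertiary hydroperoxide 14 (not isolated)
Conditions: Mn(OAc)3·2H2O (20 mol %), O2 (1 atm), AcOH, 23 °C; then PPh3 (1.2 equiv), CH2Cl2, 0 °C
Reagents that add atoms: dioxygen, O=O
Why: Proposed new method: Mn(OAc)3 oxidises the C2–C4 enol to the C3 radical, which adds to C2′ of the endo C7 prenyl group lying directly beneath it (homoadamantane ring; the CMe2 end turns away from the C8 gem-dimethyl group, setting C2′), the tertiary C3′ radical captures O2, the peroxyl radical closes 7-exo onto C2″ of the C3 prenyl group (setting C2″ under substrate control), the new tertiary radical captures a second O2 and is reduced to hydroperoxide 14, and PPh3 then reduces only the OOH group and leaves the hindered dialkyl peroxide; the closest known reaction types are the Mn(OAc)3/O2 synthesis of 1,2-dioxan-3-ols from 1,3-diketones and alkenes, Mn(OAc)3 radical cyclisations of prenylated acylphloroglucinols, and peroxyl-radical cyclisation with oxygen capture followed by PPh3 reduction of the hydroperoxide.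

**Compound list**

1 | (R)-lavandulol, (2R)-5-methyl-2-(prop-1-en-2-yl)hex-4-en-1-ol | OC[C@@H](C(C)=C)CC=C(C)C | starting material
2 | (R)-lavandulyl iodide, (2R)-1-iodo-5-methyl-2-(prop-1-en-2-yl)hex-4-ene | IC[C@@H](C(C)=C)CC=C(C)C | intermediate
3 | dimethyl malonate | COC(=O)CC(=O)OC | starting material
4 | dimethyl 2-[(2S)-lavandulyl]propanedioate | COC(=O)C(C[C@@H](C(C)=C)CC=C(C)C)C(=O)OC | intermediate
5 | geranyl bromide, (2E)-1-bromo-3,7-dimethylocta-2,6-diene | BrC/C=C(\C)CCC=C(C)C | starting material
6 | dimethyl 2-geranyl-2-[(2S)-lavandulyl]propanedioate | COC(=O)C(C/C=C(\C)CCC=C(C)C)(C[C@@H](C(C)=C)CC=C(C)C)C(=O)OC | intermediate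
7 | 1-phenylbutane-1,3-dione (benzoylacetone) | CC(=O)CC(=O)c1ccccc1 | starting material
8 | prenyl bromide, 1-bromo-3-methylbut-2-ene | BrCC=C(C)C | starting material
9 | 7-methyl-1-phenyloct-6-ene-1,3-dione | CC(C)=CCCC(=O)CC(=O)c1ccccc1 | intermediate
10 | (6S)-2-benzoyl-6-geranyl-3,5-dihydroxy-6-[(2S)-lavandulyl]-4-prenylcyclohexa-2,4-dien-1-one (one enol tautomer drawn; ring position 6 is C5) | O=C1C(C(=O)c2ccccc2)=C(O)C(CC=C(C)C)=C(O)[C@]1(C/C=C(\C)CCC=C(C)C)C[C@@H](C(C)=C)CC=C(C)C | intermediate
11 | (6S)-4-benzoyl-6-geranyl-3-hydroxy-6-[(2S)-lavandulyl]-5-oxo-2-prenylcyclohexa-1,3-dien-1-yl 2,2-dimethylpropanoate (O4 pivalate of 10) | O=C1C(C(=O)c2ccccc2)=C(O)C(CC=C(C)C)=C(OC(=O)C(C)(C)C)[C@]1(C/C=C(\C)CCC=C(C)C)C[C@@H](C(C)=C)CC=C(C)C | intermediate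
12 | (1S,5S,7S)-1-benzoyl-5-geranyl-8,8-dimethyl-2,9-dioxo-3,7-diprenylbicyclo[3.3.1]non-3-en-4-yl 2,2-dimethylpropanoate (C7 prenyl endo; not isolated) | CC(C)=CCC/C(C)=C/C[C@]12C[C@H](CC=C(C)C)C(C)(C)[C@@](C(=O)c3ccccc3)(C2=O)C(=O)C(CC=C(C)C)=C1OC(=O)C(C)(C)C | intermediate
13 | (1S,5S,7S)-1-benzoyl-5-geranyl-4-hydroxy-8,8-dimethyl-3,7-diprenylbicyclo[3.3.1]non-3-ene-2,9-dione (C7 prenyl endo, on the side of the C2–C4 bridge; 4-enol tautomer drawn) | CC(C)=CCC/C(C)=C/C[C@]12C[C@H](CC=C(C)C)C(C)(C)[C@@](C(=O)c3ccccc3)(C2=O)C(=O)C(CC=C(C)C)=C1O | intermediate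
14 | C3″ hydroperoxide of 15 (OOH in place of the tertiary OH; not isolated) | CC(C)=CCC/C(C)=C/C[C@]12C[C@@H]3C[C@@H]4C(C)(C)OO[C@H](C(C)(C)OO)C[C@@]4(C1=O)C(=O)[C@](C(=O)c1ccccc1)(C2=O)C3(C)C | intermediate
15 | CNP0148771.1: 1-benzoyl-5-geranyl homoadamantane trione with a 1,2-dioxepane fused at C3–C2′ and a 2-hydroxypropan-2-yl group on C2″; (1R,3R,5S,7S,2′S,2″S) in the labels used here | CC(C)=CCC/C(C)=C/C[C@]12C[C@@H]3C[C@@H]4C(C)(C)OO[C@H](C(C)(C)O)C[C@@]4(C1=O)C(=O)[C@](C(=O)c1ccccc1)(C2=O)C3(C)C | target

**Step count and risks**

Total step count: 8. Longest linear sequence: 7 (1 → 2 → 4 → 6 → 10 → 11 → 13 → 15; step 4 is the side branch).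

The three steps most likely to fail:

1. Step 7 (cation-type closure to the type A bicycle). Risks: the triketonate may trap the tertiary centre through oxygen instead of C1; the endo arrangement of the C7 prenyl group makes the C–C closure strained; the C8 radical may add to the geranyl alkene before it is oxidised; the N–F oxidant may fluorinate the enol. At best half of the material (the series with the C5 configuration of the target) can give 13. Fallback, setting out from 11 and coming back at 12: the same hydrogen-atom-transfer conditions are run to the kinetic O-trapped product, the cyclic enol ether F1, which is isolated. Its tertiary C8–O bond is then re-ionised with BF3·OEt2 and 2,6-di-tert-butylpyridine in CH2Cl2 at –40 °C. The triketone is a good leaving group, so the ion pair re-forms without free acid and collapses at C1 to the C–C bonded bicycle 12 (an O-to-C 1,3-shift), which rejoins the route before the methanolysis.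

2. Step 8 (aerobic radical cascade). Risks: the first peroxyl radical may be reduced before the slow 7-exo closure; it may close onto the C4 carbonyl as a peroxy-hemiketal; C3 may be oxygenated directly; C2″ may form as the wrong epimer; the manganese salts may degrade the hydroperoxide. Fallback, setting out from 13 and coming back at 14: the Mn(OAc)3/O2 oxidation is stopped after the first oxygen capture (added Mn(OAc)2, short time) and the homoadamantane tertiary hydroperoxide F2 is isolated. Its peroxyl radical is then generated on purpose under metal-free chain conditions (di-tert-butyl hyponitrite, O2, benzene, 35 °C), where nothing reduces it before it closes 7-exo and captures the second O2 to give 14. PPh3 then gives 15 as before.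

3. Step 5 (double Claisen on a hindered diester). Risks: the secondary carbanion of the dianion of 9 may not acylate the neopentyl-type ester, or the ring closure may stall at the open triketo ester. Fallback, setting out from 6 and coming back at 10 (again as the 1:1 pair with its C5 epimer): 6 is saponified (KOH, aqueous MeOH, then cold acidification) to the diacid F3. This is converted under neutral conditions with 1-chloro-N,N,2-trimethylprop-1-en-1-amine into the dichloride F4. F4 is added to the dilithio dianion of 9 at –78 °C; the acid chloride carbonyls accept both the hindered carbanion and the ring-closing C-acylation far more readily than the methyl esters.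

**Further compounds**

F1 | step 7 | (3S,4aR)-8-benzoyl-4a-geranyl-2,2-dimethyl-7-oxo-3,6-diprenyl-3,4,4a,7-tetrahydro-2H-chromen-5-yl 2,2-dimethylpropanoate (cyclic enol ether from O9–C8 closure of 11) | O1C(C)(C)[C@@H](CC=C(C)C)C[C@]2(C/C=C(\C)CCC=C(C)C)C1=C(C(=O)c1ccccc1)C(=O)C(CC=C(C)C)=C2OC(=O)C(C)(C)C
F2 | step 8 | homoadamantane tertiary hydroperoxide (C3–C2′ bond closed, OOH on C3′, C3 prenyl intact; C1, C3, C5, C7 and C2′ arranged as in 15) | CC(C)=CCC/C(C)=C/C[C@]12C[C@@H]3C[C@H](C(C)(C)OO)[C@](CC=C(C)C)(C1=O)C(=O)[C@](C(=O)c1ccccc1)(C2=O)C3(C)C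
F3 | step 5 | 2-geranyl-2-[(2S)-lavandulyl]propanedioic acid | OC(=O)C(C/C=C(\C)CCC=C(C)C)(C[C@@H](C(C)=C)CC=C(C)C)C(=O)O
F4 | step 5 | 2-geranyl-2-[(2S)-lavandulyl]propanedioyl dichloride | ClC(=O)C(C/C=C(\C)CCC=C(C)C)(C[C@@H](C(C)=C)CC=C(C)C)C(Cl)=O
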